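## Analysis of the target

Target 20 is a 2,3-trans-dihydroflavonol: a chroman-4-one (ring C fused to ring A) with a 4-hydroxy-3-methoxyphenyl group (ring B) at C2 and a hydroxyl at C3. Ring A carries a free hydroxyl at C5, hydrogen-bonded to the C4 carbonyl, and a 3-methylbut-2-enyl (prenyl) ether at C7. The two stereocentres are adjacent, C2 (R) and C3 (R), with the aryl group and the C3 hydroxyl trans-diequatorial. In an open-chain precursor this is the anti (erythro) arrangement of the two oxygens. C3–H is α to the ketone and O1 is β to it, so base can epimerise C3 or open ring C by β-elimination to a chalcone, which erases C2. The aryl prenyl ether is acid-labile and its alkene rules out hydrogenolysis. The synthesis is hard because the anti pair must be set and ring C closed without scrambling either centre, and because the C5 and C7 oxygens of ring A must be told apart. The strategy rests on one feature: O1 (at C8a) and the C5 oxygen both lie ortho to the C4 carbonyl, with C7 on the axis between them. Ring A can therefore come from a symmetric 2,6-difluoro-4-(prenyloxy)phenyl ketone, in which either fluorine is activated for displacement by the C2 hydroxyl and the other stays as a latent C5 hydroxyl.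

## Retrosynthetic reasoning

**20 ⇒ 19.** The last disconnection removes only the two O–CH2 acetal bonds at O3 and at the ring B phenol. Both oxygens carry the same group, so one operation frees them. The forward step must spare the prenyl ether and leave C2 and C3 alone.

**19 ⇒ 17.** The C5–O bond is traced back to a C5–F bond. The oxygen is introduced after ring closure because the fluorine keeps ring A symmetric and electron-poor for the key step. The same ortho-carbonyl activation then lets an oxygen nucleophile replace it. Once the C5 phenoxide exists, the ketone is deactivated and C3 is harder to enolise.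

**17 ⇒ 16 (key disconnection).** The O1–C8a bond is cut, not the O1–C2 bond. Cutting O1–C2 would make the benzylic carbon the electrophile, and next to an electron-rich ring B such a substitution tends to run through a cation and lose configuration. Cutting at the aryl carbon leaves both stereocentres untouched and turns ring A into a difluoroarene with no regiochemical choice. The forward reaction must give six-ring O-arylation faster than retro-aldol cleavage and must not epimerise C3, so the C3 oxygen is capped as an ether-type MOM group.

**16 ⇒ 15 ⇒ 13 + 14.** The C4–C4a bond is cut between a Weinreb amide 13 and aryllithium 14. Compound 14 comes from 3 by deprotonation at the carbon flanked by both fluorines, and 3 comes from 1 and 2. The benzylic hydroxyl is carried as a silyl ether (12, 13, 15) because a metal aldolate would fragment during the organometallic steps.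

**13 ⇒ 12 ⇒ 11 ⇒ 5 + 9.** The bond between the two stereocentres is an aldol bond. Cutting it gives aldehyde 5 and a glycolate ketene acetal 9 that already carries the future C3 oxygen as its MOM ether, so the two hydroxyls never need to be differentiated later. The forward aldol must be anti-selective and enantioselective, and both centres are set in that one step. A thioester is chosen because this class of ketene acetal gives anti adducts with a chiral Lewis acid promoter and is easily exchanged for the Weinreb amide.

**9 ⇒ 8 ⇒ 7 ⇒ 6, and 5 ⇒ 4.** The ketene acetal goes back through thioester 8 and ester 7 to 6. Aldehyde 5 is the protected form of 4.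

## Alternatives that were turned down

**Alternative 1: ring A built last by a Claisen-type cyclisation.**
- Disconnection: C4a–C5, with ring A traced to a keto-ester chain on a preformed, stereodefined dihydropyranone A1.
- Forward key step: under a magnesium alkoxide the extended enolate of the vinylogous ester in A1 acylates through C4a onto the terminal ester. Loss of methanol and enolisation aromatise the new ring to the 5,7-dihydroxy compound A2.
- For: both ring A oxygens arrive in place without any aryl–heteroatom exchange. Silyl protection allows a fluoride endgame with no acid near the prenyl ether. On that point it is stronger than the chosen route.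
- Against: in A1 the ring oxygen is β and C3–H is α to the C4 carbonyl. The basic, chelating conditions of the cyclisation are those under which ring C can open or C3 can epimerise. The chain has several acidic sites and could also close by aldol condensation to a different arene. A2 has two free phenols, so the prenyl group must be placed on O7 selectively afterwards. A silyl ether on C3 can migrate under base. Building A1 costs more steps than buying ring A.
- Comparison: the chosen strategy offers a purchased ring A with its two oxygens differentiated from step 1, and a ring closure under weak base with C3 capped by a group that cannot migrate.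

**Alternative 2: Friedel–Crafts closure.**
- Disconnection: C4–C4a, from acid A3 in which O1–C2 is already an aryl ether to a symmetric bis(benzyloxy)phenyl ring.
- Forward key step: activation of A3 as a mixed anhydride and intramolecular acylation ortho to O1 give A4.
- For: the ring is electron-rich and symmetric, so the acylation is fast and regiochemically unambiguous. This equals the chosen strategy on that point. No fluoride exchange is needed, which is an advantage.
- Against: A3 needs a configurationally defined secondary benzylic aryl ether, made by substitution at the benzylic carbon of an electron-rich system, where scrambling is likely. The same C2–O bond can ionise under the acidic acylation conditions. Benzyl ethers cannot be hydrogenolysed without reducing the prenyl alkene, and Lewis acids that cleave them also cleave prenyl ethers. O5 and O7 are not differentiated in A4.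
- Comparison: the chosen strategy never substitutes at C2 and needs no hydrogenolysis. Step counts are similar up to ring closure and longer for this alternative afterwards (deprotection and selective prenylation).

**Alternative 3: aryne annulation.**
- Disconnection: O1–C8a and C4–C4a together, from hydroxy ester A5 and silylaryl triflate A6.
- Forward key step: fluoride releases the aryne from A6. The alkoxide of A5 adds to the aryne carbon remote from the flanking alkoxy group, and the aryl anion is acylated by the ester to give A7.
- For: it is the most convergent plan. It makes both bonds to ring A in one operation and needs neither the Weinreb amide nor silyl protection, so up to ring C it is shorter than the chosen route.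
- Against: the aryl anion can be protonated by unreacted A5 faster than it attacks a hindered ester, which gives an open aryl ether. The alkoxide of A5 is an aldolate that can fragment. A6 takes several steps to make. A7 carries the same acetal on O7 as on every other oxygen, so the prenyl group must be added after global deprotection by selective alkylation.
- Comparison: the chosen route makes the same two bonds in two separate steps of dependable type, from a cheap symmetric arene, with the prenyl ether in place from step 1.

Key step: step 11

## Route

Assumption: the sense of induction and the anti preference of the tin-promoted aldol addition (step 6) are taken to be those of the corresponding benzyloxy-substituted ketene acetal. Should the sense prove reversed, the antipodal diamine would be used with no other change.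

Step 1
Reactants: 1 3,5-difluorophenol; 2 1-bromo-3-methylbut-2-ene (prenyl bromide)
Product: 3 1,3-difluoro-5-(3-methylbut-2-enyloxy)benzene
Conditions: K2CO3, acetone, reflux
Reagents that add atoms: none
Why: Williamson ether synthesis; the phenoxide of 1 displaces bromide at the primary allylic carbon of 2 by SN2, and carbonate in acetone favours O- over C-alkylation.

Step 2
Reactants: 4 vanillin
Product: 5 3-methoxy-4-(methoxymethoxy)benzaldehyde
Conditions: MOMCl, iPr2NEt, CH2Cl2, 0 °C → rt
Reagents that add atoms: chloromethyl methyl ether, COCCl
Why: O-alkylation of the phenol with a chloromethyl ether and a hindered amine; the acetal masks the phenol through the organometallic and basic steps and is removed together with the C3 acetal at the end.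

Step 3
Reactants: 6 methyl glycolate
Product: 7 methyl 2-(methoxymethoxy)acetate
Conditions: MOMCl, iPr2NEt, CH2Cl2, 0 °C → rt
Reagents that add atoms: chloromethyl methyl ether, COCCl
Why: The same alkylation on the primary hydroxyl; this MOM group becomes the cap on the C3 oxygen, an ether-type group that can neither migrate nor act as a nucleophile in the ring closure.

Step 4
Reactants: 7 methyl 2-(methoxymethoxy)acetate
Product: 8 S-ethyl 2-(methoxymethoxy)ethanethioate
Conditions: Al(CH3)3, EtSH, CH2Cl2, 0 °C → rt
Reagents that add atoms: ethanethiol, CCS
Why: Ester-to-thioester exchange with the dimethylaluminium thiolate formed in the flask; the thiolate is delivered to the ester carbonyl and methoxide stays on aluminium, and the acetal should tolerate the reagent at or below room temperature.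

Step 5
Reactants: 8 S-ethyl 2-(methoxymethoxy)ethanethioate
Product: 9 (Z)-1-(ethylsulfanyl)-2-(methoxymethoxy)-1-(trimethylsilyloxy)ethene
Conditions: LiN(iPr)2, Me3SiCl, THF, −78 °C
Reagents that add atoms: chlorotrimethylsilane, C[Si](C)(C)Cl
Why: Kinetic deprotonation of the thioester and O-silylation of the lithium enolate give the silyl ketene thioacetal needed for a Mukaiyama aldol addition; the Z isomer (alkoxy cis to the ethylsulfanyl group) is expected by analogy with the benzyloxy analogue.

Step 6
Reactants: 5 3-methoxy-4-(methoxymethoxy)benzaldehyde; 9 (Z)-1-(ethylsulfanyl)-2-(methoxymethoxy)-1-(trimethylsilyloxy)ethene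
Product: 11 S-ethyl (2R,3R)-3-hydroxy-2-(methoxymethoxy)-3-[3-methoxy-4-(methoxymethoxy)phenyl]propanethioate, via O-trimethylsilyl aldol adduct 10 (not isolated)
Conditions: Sn(OSO2CF3)2, (S)-1-ethyl-2-(piperidin-1-ylmethyl)pyrrolidine, Bu2Sn(OAc)2, CH2Cl2, −78 °C; then 1 M HCl–THF (1:20), 0 °C
Reagents that add atoms: none
Why: Asymmetric Mukaiyama aldol addition promoted by a chiral diamine complex of divalent tin triflate; the diamine-bound tin activates the aldehyde and shields one of its faces, the ketene acetal adds through an open transition state, and coordination of the α-alkoxy oxygen to tin makes α-alkoxy thioester acetals anti-selective, so both stereocentres (2R,3R) are set here under reagent control.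

Step 7
Reactants: 11 S-ethyl (2R,3R)-3-hydroxy-2-(methoxymethoxy)-3-[3-methoxy-4-(methoxymethoxy)phenyl]propanethioate
Product: 12 S-ethyl (2R,3R)-2-(methoxymethoxy)-3-[3-methoxy-4-(methoxymethoxy)phenyl]-3-(triethylsilyloxy)propanethioate
Conditions: Et3SiCl, imidazole, DMF, 0 °C → rt
Reagents that add atoms: chlorotriethylsilane, CC[Si](Cl)(CC)CC
Why: Silylation of the benzylic hydroxyl, so that neither the magnesium amide of step 8 nor the aryllithium of step 9 generates an aldolate that could cleave by retro-aldol reaction; the triethylsilyl group is chosen because buffered fluoride removes it later without base.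

Step 8
Reactants: 12 S-ethyl (2R,3R)-2-(methoxymethoxy)-3-[3-methoxy-4-(methoxymethoxy)phenyl]-3-(triethylsilyloxy)propanethioate
Product: 13 (2R,3R)-N-methoxy-2-(methoxymethoxy)-3-[3-methoxy-4-(methoxymethoxy)phenyl]-N-methyl-3-(triethylsilyloxy)propanamide
Conditions: MeNHOMe·HCl, iPrMgCl, THF, −20 → 0 °C
Reagents that add atoms: N,O-dimethylhydroxylamine hydrochloride, CNOC.Cl
Why: Aminolysis of the thioester by the chloromagnesium amide of N,O-dimethylhydroxylamine gives the Weinreb amide; thioesters react faster than O-esters, so low temperature suffices and the α-stereocentre should not be enolised.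

Step 9
Reactants: 3 1,3-difluoro-5-(3-methylbut-2-enyloxy)benzene; 13 (2R,3R)-N-methoxy-2-(methoxymethoxy)-3-[3-methoxy-4-(methoxymethoxy)phenyl]-N-methyl-3-(triethylsilyloxy)propanamide
Product: 15 (2R,3R)-1-[2,6-difluoro-4-(3-methylbut-2-enyloxy)phenyl]-2-(methoxymethoxy)-3-[3-methoxy-4-(methoxymethoxy)phenyl]-3-(triethylsilyloxy)propan-1-one, via 2,6-difluoro-4-(3-methylbut-2-enyloxy)phenyllithium 14 (not isolated)
Conditions: n-BuLi, THF, −78 °C; then 13, −78 °C; sat. aq. NH4Cl, −78 °C
Reagents that add atoms: none
Why: Directed ortho-metalation of 3 at the carbon between the two fluorines (the most acidic position), then Weinreb ketone synthesis; the chelated tetrahedral intermediate holds until the quench so the ketone forms only once, and the temperature stays at −78 °C because 2,6-difluorophenyllithiums lose LiF to give arynes on warming.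

Step 10
Reactants: 15 (2R,3R)-1-[2,6-difluoro-4-(3-methylbut-2-enyloxy)phenyl]-2-(methoxymethoxy)-3-[3-methoxy-4-(methoxymethoxy)phenyl]-3-(triethylsilyloxy)propan-1-one
Product: 16 (2R,3R)-1-[2,6-difluoro-4-(3-methylbut-2-enyloxy)phenyl]-3-hydroxy-2-(methoxymethoxy)-3-[3-methoxy-4-(methoxymethoxy)phenyl]propan-1-one
Conditions: HF·pyridine, pyridine, THF, 0 °C
Reagents that add atoms: none
Why: Buffered HF·pyridine cleaves the triethylsilyl ether without generating an alkoxide, so the hydroxy ketone can be isolated before any base is present; the MOM ethers, the prenyl ether and the aryl fluorides should be inert.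

Step 11
Reactants: 16 (2R,3R)-1-[2,6-difluoro-4-(3-methylbut-2-enyloxy)phenyl]-3-hydroxy-2-(methoxymethoxy)-3-[3-methoxy-4-(methoxymethoxy)phenyl]propan-1-one
Product: 17 (2R,3R)-5-fluoro-3-(methoxymethoxy)-2-[3-methoxy-4-(methoxymethoxy)phenyl]-7-(3-methylbut-2-enyloxy)chroman-4-one
Conditions: Cs2CO3, DMF, 0 °C → rt
Reagents that add atoms: none
Why: Carbonate deprotonates the C2 hydroxyl reversibly and the alkoxide adds to C8a, one of the two equivalent fluorine-bearing carbons ortho to the C4 carbonyl; the charge of the Meisenheimer intermediate is taken up by the ketone and fluoride is expelled, so O1–C8a forms by addition–elimination. The closest known reaction type is the intramolecular SNAr of alkoxides onto ortho-fluoroaryl ketones, which gives chroman-4-ones and flavanones. Ring C closes as a six-membered ring; read as conjugate addition to the C4a–C8a bond of the aryl ketone it is a 6-endo-trig closure, and the chain C2–C3–C4–C4a places the oxygen within reach of C8a without strain. No stereocentre is created: no bond to C2 or C3 is broken, and the anti relationship of 16 maps onto the 2,3-trans arrangement of 17. Regioselectivity is not an issue because the two fluorines are equivalent by symmetry. Selectivity for the six-membered ring is secured by the MOM cap on the C3 oxygen, which removes the only nucleophile that could close a five-membered ring and cannot migrate as a silyl group would. The step still needs ring closure to outrun retro-aldol cleavage of the aldolate and enolisation at C3; the doubly activated fluoroarene, the weak heterogeneous base, the low temperature and the greater stability of the trans product all favour this. The fluorine left at C5 stays ortho to the carbonyl and is the handle for step 12.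

Step 12
Reactants: 17 (2R,3R)-5-fluoro-3-(methoxymethoxy)-2-[3-methoxy-4-(methoxymethoxy)phenyl]-7-(3-methylbut-2-enyloxy)chroman-4-one
Product: 19 (2R,3R)-5-hydroxy-3-(methoxymethoxy)-2-[3-methoxy-4-(methoxymethoxy)phenyl]-7-(3-methylbut-2-enyloxy)chroman-4-one, via O-aryl acetohydroxamate 18 (not isolated)
Conditions: CH3C(O)NHOH, K2CO3, DMSO, 70 °C
Reagents that add atoms: acetohydroxamic acid, CC(=O)NO
Why: SNAr of the remaining fluoride, still ortho to the C4 carbonyl, by the acetohydroxamate anion acting as a hydroxide surrogate, then Lossen-type fragmentation of the O-aryl hydroxamate under the same conditions to the phenoxide; once formed, the C5 phenoxide deactivates the ketone and shields C3 from enolisation.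

Step 13
Reactants: 19 (2R,3R)-5-hydroxy-3-(methoxymethoxy)-2-[3-methoxy-4-(methoxymethoxy)phenyl]-7-(3-methylbut-2-enyloxy)chroman-4-one
Product: 20 (2R,3R)-3,5-dihydroxy-2-(4-hydroxy-3-methoxyphenyl)-7-(3-methylbut-2-enyloxy)chroman-4-one
Conditions: HCl (1–2 M) in MeOH, rt → 40 °C
Reagents that add atoms: none
Why: Acid-catalysed methanolysis of both MOM acetals, the aryl one fast and the C3 one slower; the acid is kept dilute and the temperature low to spare the aryl prenyl ether, and no bond at C2 or C3 is broken, so the product is the (2R,3R) target.

## Compound list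

1 | 3,5-difluorophenol | Oc1cc(F)cc(F)c1 | starting material
2 | 1-bromo-3-methylbut-2-ene (prenyl bromide) | CC(C)=CCBr | starting material
3 | 1,3-difluoro-5-(3-methylbut-2-enyloxy)benzene | CC(C)=CCOc1cc(F)cc(F)c1 | intermediate
4 | vanillin | COc1cc(C=O)ccc1O | starting material
5 | 3-methoxy-4-(methoxymethoxy)benzaldehyde | COCOc1ccc(C=O)cc1OC | intermediate
6 | methyl glycolate | COC(=O)CO | starting material
7 | methyl 2-(methoxymethoxy)acetate | COCOCC(=O)OC | intermediate
8 | S-ethyl 2-(methoxymethoxy)ethanethioate | CCSC(=O)COCOC | intermediate
9 | (Z)-1-(ethylsulfanyl)-2-(methoxymethoxy)-1-(trimethylsilyloxy)ethene | CCS/C(O[Si](C)(C)C)=C\OCOC | intermediate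
10 | S-ethyl (2R,3R)-2-(methoxymethoxy)-3-[3-methoxy-4-(methoxymethoxy)phenyl]-3-(trimethylsilyloxy)propanethioate | COc1cc([C@@H](O[Si](C)(C)C)[C@@H](OCOC)C(=O)SCC)ccc1OCOC | intermediate
11 | S-ethyl (2R,3R)-3-hydroxy-2-(methoxymethoxy)-3-[3-methoxy-4-(methoxymethoxy)phenyl]propanethioate | COc1cc([C@@H](O)[C@@H](OCOC)C(=O)SCC)ccc1OCOC | intermediate
12 | S-ethyl (2R,3R)-2-(methoxymethoxy)-3-[3-methoxy-4-(methoxymethoxy)phenyl]-3-(triethylsilyloxy)propanethioate | COc1cc([C@@H](O[Si](CC)(CC)CC)[C@@H](OCOC)C(=O)SCC)ccc1OCOC | intermediate
13 | (2R,3R)-N-methoxy-2-(methoxymethoxy)-3-[3-methoxy-4-(methoxymethoxy)phenyl]-N-methyl-3-(triethylsilyloxy)propanamide | COc1cc([C@@H](O[Si](CC)(CC)CC)[C@@H](OCOC)C(=O)N(C)OC)ccc1OCOC | intermediate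
14 | 2,6-difluoro-4-(3-methylbut-2-enyloxy)phenyllithium | [Li]c1c(F)cc(OCC=C(C)C)cc1F | intermediate
15 | (2R,3R)-1-[2,6-difluoro-4-(3-methylbut-2-enyloxy)phenyl]-2-(methoxymethoxy)-3-[3-methoxy-4-(methoxymethoxy)phenyl]-3-(triethylsilyloxy)propan-1-one | COc1cc([C@@H](O[Si](CC)(CC)CC)[C@@H](OCOC)C(=O)c2c(F)cc(OCC=C(C)C)cc2F)ccc1OCOC | intermediate
16 | (2R,3R)-1-[2,6-difluoro-4-(3-methylbut-2-enyloxy)phenyl]-3-hydroxy-2-(methoxymethoxy)-3-[3-methoxy-4-(methoxymethoxy)phenyl]propan-1-one | COc1cc([C@@H](O)[C@@H](OCOC)C(=O)c2c(F)cc(OCC=C(C)C)cc2F)ccc1OCOC | intermediate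
17 | (2R,3R)-5-fluoro-3-(methoxymethoxy)-2-[3-methoxy-4-(methoxymethoxy)phenyl]-7-(3-methylbut-2-enyloxy)chroman-4-one | COc1cc([C@H]2Oc3cc(OCC=C(C)C)cc(F)c3C(=O)[C@@H]2OCOC)ccc1OCOC | intermediate
18 | N-{[(2R,3R)-3-(methoxymethoxy)-2-[3-methoxy-4-(methoxymethoxy)phenyl]-7-(3-methylbut-2-enyloxy)-4-oxochroman-5-yl]oxy}acetamide | COc1cc([C@H]2Oc3cc(OCC=C(C)C)cc(ONC(C)=O)c3C(=O)[C@@H]2OCOC)ccc1OCOC | intermediate
19 | (2R,3R)-5-hydroxy-3-(methoxymethoxy)-2-[3-methoxy-4-(methoxymethoxy)phenyl]-7-(3-methylbut-2-enyloxy)chroman-4-one | COc1cc([C@H]2Oc3cc(OCC=C(C)C)cc(O)c3C(=O)[C@@H]2OCOC)ccc1OCOC | intermediate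
20 | (2R,3R)-3,5-dihydroxy-2-(4-hydroxy-3-methoxyphenyl)-7-(3-methylbut-2-enyloxy)chroman-4-one | COc1cc([C@H]2Oc3cc(OCC=C(C)C)cc(O)c3C(=O)[C@@H]2O)ccc1O | target

## Step count and least certain steps

Total: 13 steps. Longest linear sequence: 11 steps (steps 3–13, from 6 to 20).

**Step 11 (key step).**
- Risk: the caesium aldolate of 16 may cleave by retro-aldol reaction (back to 5 and a ketone enolate) before it arylates. After closure, deprotonation at C3 may epimerise that centre or open ring C by β-elimination of the O1 phenoxide, which would erase C2. Both follow from the β-oxido ketone in 16 and the acidic C3–H in 17.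
- Fallback: set out from silyl ether 15 and treat it with a catalytic amount of CsF in DMF. Fluoride releases the alkoxide from silicon only in low concentration, the alkoxide arylates, and the expelled fluoride carries the chain. No carbonate or other Brønsted base is present and the free aldolate never builds up. The sequence returns at 17 and makes no new compound.

**Step 6.**
- Risk: poor facial or anti/syn selectivity. The second oxygen of the MOM group may bind tin differently from a benzyl ether, and aldehyde 5 is electron-rich and can bind the promoter through its vicinal methoxy/MOM oxygens, which would also slow the addition.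
- Fallback: a different carbon–carbon bond construction starting from 5. An iridium-catalysed transfer-hydrogenative anti-(α-benzoyloxy)allylation with prop-2-ene-1,1-diyl dibenzoate ([Ir(cod)Cl]2, the SEGPHOS antipode that delivers the required sense, a nitrobenzoic acid co-ligand, isopropanol as reductant) should give the anti monobenzoate F1. Silylation (Et3SiOSO2CF3, 2,6-lutidine) gives F2. Reductive removal of the benzoate with iBu2AlH at −78 °C, which avoids silyl migration, gives alcohol F3. MOMCl/iPr2NEt gives F4. Ozonolysis with Me2S work-up gives aldehyde F5. Addition of aryllithium 14 at −78 °C gives carbinol F6 as a mixture at the new centre, and Dess–Martin oxidation returns to ketone 15.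

**Step 12.**
- Risk: slow displacement. Ring A now carries two alkoxy donors and only one activating carbonyl, so heat is needed. During that time carbonate may enolise C3 and cause ring opening or epimerisation before the protective phenoxide has formed.
- Fallback: set out from 17 and install the C5 oxygen as an ether at low temperature. The sodium alkoxide of 2-(trimethylsilyl)ethanol (NaH, THF, 0 °C, alkoxide added slowly in slight deficit) gives aryl ether F7. Bu4NF in THF then fragments the silylethyl group and returns to 19.

**Step 13.**
- Risk: loss or hydration of the aryl prenyl ether while the slower C3 acetal is being cleaved. The prenyl ether ionises to a tertiary allylic cation under the same acid.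
- Fallback: set out from 19, accept loss of the prenyl group, and re-install it. Stronger acid (3 M HCl in MeOH, 50 °C) removes both acetals and the prenyl ether to give the tetraol F8. One equivalent of K2CO3 and prenyl bromide 2 in acetone then alkylates the C7 hydroxyl, the most acidic one (a vinylogous acid through the C4 carbonyl; the C5 hydroxyl is chelated, the ring B phenol is less acidic and the C3 hydroxyl is aliphatic), and returns to 20.

**Step 9.**
- Risk: decomposition of aryllithium 14 to an aryne by LiF loss if addition to the hindered amide 13 needs warming; deprotonation of the amide N-methoxy group by the organolithium is a further side path.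
- Fallback: set out from thioester 12 and aryllithium 14 (made from 3). Transmetalation of 14 with ZnCl2 gives arylzinc chloride F9, which is stable at room temperature. Palladium-catalysed coupling with 12 (PdCl2(PPh3)2, THF–toluene, a Fukuyama-type ketone synthesis) gives ketone 15 directly and bypasses 13.

## Further compounds

F1 | step 6 | (1R,2S)-1-hydroxy-1-[3-methoxy-4-(methoxymethoxy)phenyl]but-3-en-2-yl benzoate | COc1cc([C@@H](O)[C@@H](OC(=O)c2ccccc2)C=C)ccc1OCOC
F2 | step 6 | (1R,2S)-1-[3-methoxy-4-(methoxymethoxy)phenyl]-1-(triethylsilyloxy)but-3-en-2-yl benzoate | COc1cc([C@@H](O[Si](CC)(CC)CC)[C@@H](OC(=O)c2ccccc2)C=C)ccc1OCOC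
F3 | step 6 | (1R,2S)-1-[3-methoxy-4-(methoxymethoxy)phenyl]-1-(triethylsilyloxy)but-3-en-2-ol | COc1cc([C@@H](O[Si](CC)(CC)CC)[C@@H](O)C=C)ccc1OCOC
F4 | step 6 | triethyl{[(1R,2S)-2-(methoxymethoxy)-1-[3-methoxy-4-(methoxymethoxy)phenyl]but-3-enyl]oxy}silane | COc1cc([C@@H](O[Si](CC)(CC)CC)[C@@H](OCOC)C=C)ccc1OCOC
F5 | step 6 | (2R,3R)-2-(methoxymethoxy)-3-[3-methoxy-4-(methoxymethoxy)phenyl]-3-(triethylsilyloxy)propanal | COc1cc([C@@H](O[Si](CC)(CC)CC)[C@@H](OCOC)C=O)ccc1OCOC
F6 | step 6 | (1RS,2S,3R)-1-[2,6-difluoro-4-(3-methylbut-2-enyloxy)phenyl]-2-(methoxymethoxy)-3-[3-methoxy-4-(methoxymethoxy)phenyl]-3-(triethylsilyloxy)propan-1-ol | COc1cc([C@@H](O[Si](CC)(CC)CC)[C@@H](OCOC)C(O)c2c(F)cc(OCC=C(C)C)cc2F)ccc1OCOC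
F7 | step 12 | (2R,3R)-3-(methoxymethoxy)-2-[3-methoxy-4-(methoxymethoxy)phenyl]-7-(3-methylbut-2-enyloxy)-5-[2-(trimethylsilyl)ethoxy]chroman-4-one | COc1cc([C@H]2Oc3cc(OCC=C(C)C)cc(OCC[Si](C)(C)C)c3C(=O)[C@@H]2OCOC)ccc1OCOC
F8 | step 13 | (2R,3R)-3,5,7-trihydroxy-2-(4-hydroxy-3-methoxyphenyl)chroman-4-one | COc1cc([C@H]2Oc3cc(O)cc(O)c3C(=O)[C@@H]2O)ccc1O
F9 | step 9 | [2,6-difluoro-4-(3-methylbut-2-enyloxy)phenyl]zinc chloride | Cl[Zn]c1c(F)cc(OCC=C(C)C)cc1F
F0 | step 11 | none | none
A1 | alternative 1 | methyl 4-[(2R,3R)-3-(tert-butyldimethylsilyloxy)-2-[4-(tert-butyldimethylsilyloxy)-3-methoxyphenyl]-4-oxo-3,4-dihydro-2H-pyran-6-yl]-3-oxobutanoate | COc1cc([C@H]2OC(CC(=O)CC(=O)OC)=CC(=O)[C@@H]2O[Si](C)(C)C(C)(C)C)ccc1O[Si](C)(C)C(C)(C)C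
A2 | alternative 1 | (2R,3R)-3-(tert-butyldimethylsilyloxy)-2-[4-(tert-butyldimethylsilyloxy)-3-methoxyphenyl]-5,7-dihydroxychroman-4-one | COc1cc([C@H]2Oc3cc(O)cc(O)c3C(=O)[C@@H]2O[Si](C)(C)C(C)(C)C)ccc1O[Si](C)(C)C(C)(C)C
A3 | alternative 2 | (2R,3R)-2-(benzyloxy)-3-[4-(benzyloxy)-3-methoxyphenyl]-3-[3,5-bis(benzyloxy)phenoxy]propanoic acid | COc1cc([C@@H](Oc2cc(OCc3ccccc3)cc(OCc3ccccc3)c2)[C@@H](OCc2ccccc2)C(=O)O)ccc1OCc1ccccc1
A4 | alternative 2 | (2R,3R)-3,5,7-tris(benzyloxy)-2-[4-(benzyloxy)-3-methoxyphenyl]chroman-4-one | COc1cc([C@H]2Oc3cc(OCc4ccccc4)cc(OCc4ccccc4)c3C(=O)[C@@H]2OCc2ccccc2)ccc1OCc1ccccc1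
A5 | alternative 3 | methyl (2R,3R)-3-hydroxy-2-(methoxymethoxy)-3-[3-methoxy-4-(methoxymethoxy)phenyl]propanoate | COc1cc([C@@H](O)[C@@H](OCOC)C(=O)OC)ccc1OCOC
A6 | alternative 3 | 3,5-bis(methoxymethoxy)-2-(trimethylsilyl)phenyl trifluoromethanesulfonate | COCOc1cc(OCOC)c([Si](C)(C)C)c(OS(=O)(=O)C(F)(F)F)c1
A7 | alternative 3 | (2R,3R)-3,5,7-tris(methoxymethoxy)-2-[3-methoxy-4-(methoxymethoxy)phenyl]chroman-4-one | COc1cc([C@H]2Oc3cc(OCOC)cc(OCOC)c3C(=O)[C@@H]2OCOC)ccc1OCOC
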